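The pitfall here was to rank the set-ups by how low each one keeps the partner.

| flask | substrate | partner | free catalyst | second catalyst | time | remark |
|---|---|---|---|---|---|---|
| teal | 0.062 M | 1.00 equiv | 0.066 mol% | 1.3 mol% | 15 min | plug flow through a tube for 15 min, no back-mixing |
| violet | 0.062 M | 1.00 equiv (fed, over 15.0 min) | 0.066 mol% | 1.3 mol% | 15 min | all but partner at the start; partner goes in evenly over 15.0 min, the run ends at 15 min |
| grey | 0.062 M | 1.00 equiv | 0.066 mol% | 1.3 mol% | 15 min | a closed flask charged with all of it at once and left for 15 min |
| ochre | 0.062 M | 1.00 equiv | 0.066 mol% | 1.3 mol% |  | one stirred flow tank at steady state, fed with the mixture as stated, mean residence time 15 min |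

    substrate + free catalyst ⇌ free catalyst + intermediate (K1 = 0.47, k1 = 85.4 M⁻¹ s⁻¹)
    partner + second catalyst + intermediate → second catalyst + target (k2 = 926 M⁻² s⁻¹)
    partner → decomposed reagent (k3 = 0.00202 s⁻¹)
    partner + target → over-reaction product (k4 = 0.198 M⁻¹ s⁻¹)

- the set-up with the highest amount of target at the outlet or at the end, in percent of the substrate put in ("none" if the first two lie within 2 percentage points) (teal / violet / grey / ochre / none)
- amount of target at the outlet or at the end, in percent of the substrate put in, teal
- amount of target at the outlet or at the end, in percent of the substrate put in, violet
- amount of target at the outlet or at the end, in percent of the substrate put in, grey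
- amount of target at the outlet or at the end, in percent of the substrate put in, ochre

- the stated concentrations are those of everything mixed, before any reaction; amounts are the same in each set-up
- the feed brings no volume worth counting
- run time (teal): 15 min

I had to choose the set-up for the next run and say how far target could climb in it. The steps that consume partner are each first order in partner, so its concentration cancels from any ratio of them. I therefore carried the selectivity factor S = 3.77, the rate constant of target formation times the concentration of second catalyst, divided by the rate constant of over-reaction. With I and P the concentrations of intermediate and target, target formation runs S·I/P times as fast as over-reaction. While partner is present, target gains as long as that ratio stands above one.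

Teal and grey start with no intermediate. At their start, partner decomposes at 0.00751 M min⁻¹, while the first step runs forward at 0.0130 M min⁻¹. Violet also starts with no intermediate, but it feeds partner at 0.00413 M min⁻¹, a third of that first-step rate, so I chose violet: its later partner meets intermediate made in the meantime.

Then I reckoned the stall level, in rounds. I took intermediate as the fraction φ = 0.320 of the substrate pool, which gives a = Sφ = 1.21. In the first round I ignored over-reaction product. Setting S·I equal to P then put target at a over one plus a, or 54.7% of the substrate. In the second round I put the over-reaction product back. Each unit of it has cost two of partner, one to make the target and one to over-react it. With decomposition left out and the charge of partner used up in these two steps, target came to a over two plus a, or 37.6%. I committed to that figure for violet, with teal and grey below it.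

The forecast named violet, with 29% for teal, 34% for violet, 29% for grey and 22% for ochre. Its ground was: “Slow feeding keeps the partner low, which suppresses both loss routes”. My ground differed, since partner cancels from my ratio.

Violet gave 35.1%, against 26.1% for teal, 26.1% for grey and 22.1% for ochre. Left until 150 min, violet reached 35.8%. At 15.0 min, violet held 11.0% intermediate, so S·I/P stood at 1.18, and target there was still gaining slowly. A neighbour of violet with 5.2 mol% of second catalyst had S = 15.1 and gave 56.5%. It ended with 5.18% intermediate and a ratio of 1.38.

The numbers are those of an exercise, and the outcome is calculated.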